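**Retrosynthetic overview**
1. The strategy rests on ring A of the naphthazarin (C1, C2, C3, C4, C4a, C8a) with its C1'-oxygenated branch at C2. It is cut at C1–C8a, so C1 is the carboxyl carbon of a ten-carbon Z-enoic acid and C8a is the free ortho carbon of a 2,5-dimethoxyphenyl ring.
2. Target 25 comes from dimethoxyquinone ester 23 by oxidative demethylation, and 23 from 1-naphthol 20 by para-oxidation and exchange of the silyl ether for the isobutyrate.
3. Naphthol 20 comes from Z-acid 17 by intramolecular acylation; ring B is bought in, and ring A is the only ring formed.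
4. Acid 17 comes from propargylic alcohol 12 by hydroxyl-directed trans-hydrostannation and methoxycarbonylation, which fix the Z geometry.
5. Alcohol 12 comes from alkynol 8 and benzyl bromide 10; the (S) centre at C1' is set by Noyori transfer hydrogenation of ynone 6.

Key step: step 11

Remark: the target is drawn as one of the rapidly interconverting naphthazarin tautomers, and both drawings denote the same compound. The (S) descriptor holds in every intermediate because the priority order O > sp or sp2 carbon > CH2 > H never changes.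

**Route**

Step 1
Reactants: 1 4-methylpent-3-enoic acid
Product: 3 N-methoxy-N,4-dimethylpent-3-enamide, via acyl imidazolide 2 (not isolated)
Conditions: CDI, CH2Cl2, 0 °C to rt; then MeNH(OMe)·HCl, rt
Reagents that add atoms: N,O-dimethylhydroxylamine hydrochloride, CNOC.Cl
Why: Weinreb amide formation through the acyl imidazolide needs no added base, so the β,γ-alkene should stay out of conjugation.

Step 2
Reactants: 3 N-methoxy-N,4-dimethylpent-3-enamide; 4 trimethylsilylacetylene
Product: 6 6-methyl-1-(trimethylsilyl)hept-5-en-1-yn-3-one, via lithium acetylide 5 (not isolated)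
Conditions: 4, n-BuLi, THF, −78 °C; then 3, −78 to −20 °C; cold aq. NH4Cl
Reagents that add atoms: none
Why: Weinreb ketone synthesis, in which the chelated tetrahedral adduct survives until the cold quench, so single addition is expected and the skipped enone is exposed to base only briefly.

Step 3
Reactants: 6 6-methyl-1-(trimethylsilyl)hept-5-en-1-yn-3-one
Product: 7 (3S)-6-methyl-1-(trimethylsilyl)hept-5-en-1-yn-3-ol
Conditions: Ru[(S,S)-TsNCH(Ph)CH(Ph)NH](p-cymene) (2 mol %), i-PrOH, rt
Reagents that add atoms: none
Why: Noyori asymmetric transfer hydrogenation of an ynone, in which the (S,S)-ligand should place the alkyne as the π-directing group and deliver hydride to the face that gives the (S)-carbinol, under base-free conditions that spare the β,γ-unsaturated ketone.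

Step 4
Reactants: 7 (3S)-6-methyl-1-(trimethylsilyl)hept-5-en-1-yn-3-ol
Product: 8 (3S)-6-methylhept-5-en-1-yn-3-ol
Conditions: K2CO3 (0.2 equiv), MeOH, 0 °C to rt
Reagents that add atoms: none
Why: Methanolysis of the alkynyl C–Si bond is fast under catalytic carbonate and does not touch the carbinol centre.

Step 5
Reactants: 9 2,5-dimethoxybenzyl alcohol
Product: 10 2,5-dimethoxybenzyl bromide
Conditions: PBr3 (0.4 equiv), Et2O, 0 °C; used at once
Reagents that add atoms: phosphorus tribromide, BrP(Br)Br
Why: Conversion of a benzylic alcohol into the bromide by SN2 displacement of its phosphite ester, with the product used fresh because it does not store well.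

Step 6
Reactants: 8 (3S)-6-methylhept-5-en-1-yn-3-ol; 10 2,5-dimethoxybenzyl bromide
Product: 12 (4S)-1-(2,5-dimethoxyphenyl)-7-methyloct-6-en-2-yn-4-ol, via bis(bromomagnesium) alkynide alkoxide 11 (not isolated)
Conditions: EtMgBr (2.1 equiv), THF, 0 °C to rt; then CuI (10 mol %), 10, 45 °C
Reagents that add atoms: none
Why: CuI-catalysed alkynylation of a benzylic bromide by a magnesium acetylide; the magnesium alkoxide is too weak a nucleophile for O-benzylation, so the hydroxyl can stay free.

Step 7
Reactants: 12 (4S)-1-(2,5-dimethoxyphenyl)-7-methyloct-6-en-2-yn-4-ol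
Product: 13 (2Z,4S)-1-(2,5-dimethoxyphenyl)-7-methyl-3-(tributylstannyl)octa-2,6-dien-4-ol
Conditions: Bu3SnH (1.1 equiv), [Cp*RuCl]4 (1.5 mol %), CH2Cl2, rt
Reagents that add atoms: tributyltin hydride, CCCC[SnH](CCCC)CCCC
Why: Hydroxyl-directed ruthenium-catalysed trans-hydrostannation, in which the OH hydrogen-bonds to the chloride ligand and steers tin to the proximal alkyne carbon while H adds anti, so tin should end up cis to the ArCH2 group.

Step 8
Reactants: 13 (2Z,4S)-1-(2,5-dimethoxyphenyl)-7-methyl-3-(tributylstannyl)octa-2,6-dien-4-ol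
Product: 14 methyl (2Z,3S)-2-[2-(2,5-dimethoxyphenyl)ethylidene]-3-hydroxy-6-methylhept-5-enoate
Conditions: Pd(OAc)2 (5 mol %), Ph3As (10 mol %), 1,4-benzoquinone (1.5 equiv), CF3CO2H (20 mol %), CO (1 atm), MeOH, rt
Reagents that add atoms: carbon monoxide, [C-]#[O+]; methanol, CO
Why: Hydroxyl-assisted oxidative methoxycarbonylation of an alkenylstannane (tin-to-palladium transmetalation, CO insertion, methanolysis, reoxidation by benzoquinone), which proceeds with retention of alkene geometry and so places the ester cis to ArCH2.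

Step 9
Reactants: 14 methyl (2Z,3S)-2-[2-(2,5-dimethoxyphenyl)ethylidene]-3-hydroxy-6-methylhept-5-enoate
Product: 15 (2Z,3S)-2-[2-(2,5-dimethoxyphenyl)ethylidene]-3-hydroxy-6-methylhept-5-enoic acid
Conditions: LiOH·H2O (3 equiv), THF/MeOH/H2O, rt; then 1 M HCl to pH 3–4, 0 °C
Reagents that add atoms: lithium hydroxide, [Li+].[OH-]
Why: Saponification of the ester while the neighbouring hydroxyl is still free and unhindered, at room temperature so that hydroxide attacks the acyl carbon and not the doubly activated γ-CH2.

Step 10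
Reactants: 15 (2Z,3S)-2-[2-(2,5-dimethoxyphenyl)ethylidene]-3-hydroxy-6-methylhept-5-enoic acid
Product: 17 (2Z,3S)-3-(tert-butyldimethylsilyloxy)-2-[2-(2,5-dimethoxyphenyl)ethylidene]-6-methylhept-5-enoic acid, via bis-silylated silyl ester 16 (not isolated)
Conditions: TBSOTf (2.5 equiv), 2,6-lutidine, CH2Cl2, −78 to 0 °C; then K2CO3, MeOH/THF/H2O, rt; pH 4 buffer
Reagents that add atoms: tert-butyldimethylsilyl triflate, CC(C)(C)[Si](C)(C)OS(=O)(=O)C(F)(F)F
Why: Exhaustive silylation followed by selective methanolysis of the far more labile silyl ester is a standard way to reach a silyl-protected hydroxy acid without a second hydrolysis of a hindered ester.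

Step 11
Reactants: 17 (2Z,3S)-3-(tert-butyldimethylsilyloxy)-2-[2-(2,5-dimethoxyphenyl)ethylidene]-6-methylhept-5-enoic acid
Product: 20 2-[(1S)-1-(tert-butyldimethylsilyloxy)-4-methylpent-3-enyl]-5,8-dimethoxynaphthalen-1-ol, via mixed trifluoroacetic anhydride 18 (not isolated), via 4H-naphthalen-1-one tautomer 19 (not isolated)
Conditions: (CF3CO)2O (1.05 equiv), 2,6-di-tert-butyl-4-methylpyridine (2.5 equiv), CH2Cl2, −40 to 0 °C; aq. NaHCO3
Reagents that add atoms: none
Why: (CF3CO)2O converts the acid into acyl trifluoroacetate 18, whose acyl carbon (C1 of ring A) attacks arene carbon C6 of the 2,5-dimethoxyphenyl ring (the future C8a, ortho to a methoxy group and to the alkyl chain) in an electrophilic aromatic substitution, and ketone 19 then enolises to naphthol 20. The closest known reaction type is the intramolecular Friedel–Crafts acylation of (Z)-4-arylbut-2-enoic and Stobbe-type arylbutenoic acids to 1-naphthols under anhydride activation. Ring A closes in a 6-exo-trig attack of an aromatic carbon on the exocyclic acyl carbon, with all six ring atoms already sp2 or benzylic and held coplanar by the Z alkene. No stereocentre is formed, and the (S) centre at C1' should be retained because its silyloxy group sits next to an electron-poor acyl unit that disfavours ionisation. The step needs selectivity for the arene over the prenyl alkene and retention of the Z geometry; the rigid cis arrangement of the carboxyl and ArCH2 groups secures both, since alkene acylation would need a five-membered ring with the enoyl unit twisted out of plane, and the single open ortho position leaves no regiochemical choice. The hindered pyridine captures CF3CO2H as it forms, which should keep the silyl ether and the trisubstituted alkene intact at low temperature.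

Step 12
Reactants: 20 2-[(1S)-1-(tert-butyldimethylsilyloxy)-4-methylpent-3-enyl]-5,8-dimethoxynaphthalen-1-ol
Product: 21 2-[(1S)-1-(tert-butyldimethylsilyloxy)-4-methylpent-3-enyl]-5,8-dimethoxynaphthalene-1,4-dione
Conditions: (KSO3)2NO (Fremy's salt, 2.5 equiv), KH2PO4, H2O/acetone, 0 °C to rt
Reagents that add atoms: potassium nitrosodisulfonate, [K+].[K+].[O-]S(=O)(=O)N([O])S(=O)(=O)[O-]
Why: Teuber oxidation of a 1-naphthol through its phenoxyl radical; C2 is blocked and C4 is free, so only the 1,4-quinone can form, and the dimethoxy ring and the alkene are not touched at near-neutral pH.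

Step 13
Reactants: 21 2-[(1S)-1-(tert-butyldimethylsilyloxy)-4-methylpent-3-enyl]-5,8-dimethoxynaphthalene-1,4-dione
Product: 22 2-[(1S)-1-hydroxy-4-methylpent-3-enyl]-5,8-dimethoxynaphthalene-1,4-dione
Conditions: HF·pyridine, pyridine, THF, 0 °C to rt
Reagents that add atoms: none
Why: Fluoride-mediated desilylation with a buffered acidic fluoride source, which avoids the basic conditions that a quinone with a free C3–H does not tolerate.

Step 14
Reactants: 22 2-[(1S)-1-hydroxy-4-methylpent-3-enyl]-5,8-dimethoxynaphthalene-1,4-dione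
Product: 23 (1S)-1-(5,8-dimethoxy-1,4-dioxo-1,4-dihydronaphthalen-2-yl)-4-methylpent-3-enyl 2-methylpropanoate
Conditions: (i-PrCO)2O (1.5 equiv), DMAP (0.1 equiv), pyridine, CH2Cl2, 0 °C
Reagents that add atoms: isobutyric anhydride, CC(C)C(=O)OC(=O)C(C)C
Why: DMAP-catalysed acyl transfer to the secondary alcohol with retention at C1', since the C–O bond of the stereocentre is not broken.

Step 15
Reactants: 23 (1S)-1-(5,8-dimethoxy-1,4-dioxo-1,4-dihydronaphthalen-2-yl)-4-methylpent-3-enyl 2-methylpropanoate
Product: 25 isobutyryl alkannin, via naphthalene-1,4,5,8-tetrone ester 24 (not isolated)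
Conditions: AgO (divalent silver oxide, 4 equiv), 6 M HNO3, 1,4-dioxane, rt, 10 min; then aq. Na2S2O4, CHCl3, 0 °C
Reagents that add atoms: water, O
Why: Oxidative demethylation of the para-dimethoxy ring to the diquinone, followed by mild reduction to the naphthazarin, is the known non-Lewis-acidic way to unmask 5,8-dimethoxy-1,4-naphthoquinones that carry the 1-acyloxy-4-methylpent-3-enyl chain, and it leaves the C1'–O bond untouched.

**Compound list**
1 | 4-methylpent-3-enoic acid | CC(C)=CCC(=O)O | starting material
2 | 1-(imidazol-1-yl)-4-methylpent-3-en-1-one | CC(C)=CCC(=O)n1ccnc1 | intermediate (not isolated)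
3 | N-methoxy-N,4-dimethylpent-3-enamide | CC(C)=CCC(=O)N(C)OC | intermediate
4 | trimethylsilylacetylene | C[Si](C)(C)C#C | starting material
5 | lithium (trimethylsilyl)acetylide | [Li]C#C[Si](C)(C)C | intermediate (not isolated)
6 | 6-methyl-1-(trimethylsilyl)hept-5-en-1-yn-3-one | CC(C)=CCC(=O)C#C[Si](C)(C)C | intermediate
7 | (3S)-6-methyl-1-(trimethylsilyl)hept-5-en-1-yn-3-ol | CC(C)=CC[C@H](O)C#C[Si](C)(C)C | intermediate
8 | (3S)-6-methylhept-5-en-1-yn-3-ol | CC(C)=CC[C@H](O)C#C | intermediate
9 | 2,5-dimethoxybenzyl alcohol | COc1ccc(OC)c(CO)c1 | starting material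
10 | 2,5-dimethoxybenzyl bromide | COc1ccc(OC)c(CBr)c1 | intermediate
11 | bis(bromomagnesium) alkynide alkoxide of 8 | CC(C)=CC[C@H](O[Mg]Br)C#C[Mg]Br | intermediate (not isolated)
12 | (4S)-1-(2,5-dimethoxyphenyl)-7-methyloct-6-en-2-yn-4-ol | CC(C)=CC[C@H](O)C#CCc1cc(OC)ccc1OC | intermediate
13 | (2Z,4S)-1-(2,5-dimethoxyphenyl)-7-methyl-3-(tributylstannyl)octa-2,6-dien-4-ol | CC(C)=CC[C@H](O)/C(=C/Cc1cc(OC)ccc1OC)[Sn](CCCC)(CCCC)CCCC | intermediate
14 | methyl (2Z,3S)-2-[2-(2,5-dimethoxyphenyl)ethylidene]-3-hydroxy-6-methylhept-5-enoate | CC(C)=CC[C@H](O)/C(C(=O)OC)=C/Cc1cc(OC)ccc1OC | intermediate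
15 | (2Z,3S)-2-[2-(2,5-dimethoxyphenyl)ethylidene]-3-hydroxy-6-methylhept-5-enoic acid | CC(C)=CC[C@H](O)/C(C(=O)O)=C/Cc1cc(OC)ccc1OC | intermediate
16 | tert-butyldimethylsilyl (2Z,3S)-3-(tert-butyldimethylsilyloxy)-2-[2-(2,5-dimethoxyphenyl)ethylidene]-6-methylhept-5-enoate | CC(C)=CC[C@H](O[Si](C)(C)C(C)(C)C)/C(C(=O)O[Si](C)(C)C(C)(C)C)=C/Cc1cc(OC)ccc1OC | intermediate (not isolated)
17 | (2Z,3S)-3-(tert-butyldimethylsilyloxy)-2-[2-(2,5-dimethoxyphenyl)ethylidene]-6-methylhept-5-enoic acid | CC(C)=CC[C@H](O[Si](C)(C)C(C)(C)C)/C(C(=O)O)=C/Cc1cc(OC)ccc1OC | intermediate (key-step precursor)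
18 | mixed anhydride of 17 with trifluoroacetic acid | CC(C)=CC[C@H](O[Si](C)(C)C(C)(C)C)/C(C(=O)OC(=O)C(F)(F)F)=C/Cc1cc(OC)ccc1OC | intermediate (not isolated)
19 | 2-[(1S)-1-(tert-butyldimethylsilyloxy)-4-methylpent-3-enyl]-5,8-dimethoxy-4H-naphthalen-1-one | CC(C)=CC[C@H](O[Si](C)(C)C(C)(C)C)C1=CCc2c(OC)ccc(OC)c2C1=O | intermediate (not isolated)
20 | 2-[(1S)-1-(tert-butyldimethylsilyloxy)-4-methylpent-3-enyl]-5,8-dimethoxynaphthalen-1-ol | CC(C)=CC[C@H](O[Si](C)(C)C(C)(C)C)c1ccc2c(OC)ccc(OC)c2c1O | intermediate (key-step product)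
21 | 2-[(1S)-1-(tert-butyldimethylsilyloxy)-4-methylpent-3-enyl]-5,8-dimethoxynaphthalene-1,4-dione | CC(C)=CC[C@H](O[Si](C)(C)C(C)(C)C)C1=CC(=O)c2c(OC)ccc(OC)c2C1=O | intermediate
22 | 2-[(1S)-1-hydroxy-4-methylpent-3-enyl]-5,8-dimethoxynaphthalene-1,4-dione | CC(C)=CC[C@H](O)C1=CC(=O)c2c(OC)ccc(OC)c2C1=O | intermediate
23 | (1S)-1-(5,8-dimethoxy-1,4-dioxo-1,4-dihydronaphthalen-2-yl)-4-methylpent-3-enyl 2-methylpropanoate | CC(C)=CC[C@H](OC(=O)C(C)C)C1=CC(=O)c2c(OC)ccc(OC)c2C1=O | intermediate
24 | (1S)-4-methyl-1-(1,4,5,8-tetraoxo-1,4,5,8-tetrahydronaphthalen-2-yl)pent-3-enyl 2-methylpropanoate | CC(C)=CC[C@H](OC(=O)C(C)C)C1=CC(=O)C2=C(C1=O)C(=O)C=CC2=O | intermediate (not isolated)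
25 | isobutyryl alkannin, (1S)-1-(5,8-dihydroxy-1,4-dioxo-1,4-dihydronaphthalen-2-yl)-4-methylpent-3-enyl 2-methylpropanoate | CC(C)=CC[C@H](OC(=O)C(C)C)C1=CC(=O)c2c(O)ccc(O)c2C1=O | target

**Step count**
Total: 15 steps. Longest linear sequence: 14 steps (steps 1–4 and 6–15 from acid 1); step 5 is a one-step side branch.

**Steps most likely to fail**

Step 11 (key ring closure). Trifluoroacetic acid released during the acylation may cleave or ionise the allylic silyl ether, add to the prenyl alkene, or scramble the Z geometry. The acyl electrophile may also be intercepted by the prenyl alkene instead of the arene. If the buffered mixture stalls, less pyridine would be used so that a little free CF3CO2H remains. Fallback, setting out from acid 17: the ring is closed without any strong acid by heating 17 with Ac2O and NaOAc at about 120 °C. The mixed acetic anhydride is expected to lose a γ-proton to give a dienylketene, which closes ring A by 6π-electrocyclisation (or by direct acylation) and is trapped as 2-[(1S)-1-(tert-butyldimethylsilyloxy)-4-methylpent-3-enyl]-5,8-dimethoxynaphthalen-1-yl acetate F1. Methanolysis of F1 (K2CO3, MeOH, 0 °C) comes back to the route at naphthol 20.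

Step 15 (unmasking of the naphthazarin). The strongly oxidising nitric acid medium may degrade the trisubstituted alkene or solvolyse the acyloxy group at C1', or the oxidation of the deactivated dimethoxy ring may stop short. Fallback, setting out from 23: chelation-assisted, non-oxidative ether cleavage with BCl3 in CH2Cl2 at −78 °C. The Lewis acid is held between each quinone carbonyl and its peri methoxy group, and chloride removes the methyl groups to give the bis(dichloroboryl) chelate F2. Cold hydrolysis of F2 with aq. NaHCO3 comes back to the route at target 25.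

Step 8 (direct carbonylation of the stannane). Protodestannation by the acid additive may outrun transmetalation, or the hindered alkenyltin may transfer too slowly to palladium. Fallback, setting out from stannane 13: iododestannylation (I2, CH2Cl2, 0 °C, retention) gives (2Z,4S)-1-(2,5-dimethoxyphenyl)-3-iodo-7-methylocta-2,6-dien-4-ol F3. Classical carbonylation of F3 through oxidative addition (Pd(PPh3)4, CO 1 atm, Et3N, MeOH, 50 °C) comes back to the route at ester 14.

**Further compounds**
F1 | step 11 | 2-[(1S)-1-(tert-butyldimethylsilyloxy)-4-methylpent-3-enyl]-5,8-dimethoxynaphthalen-1-yl acetate | CC(C)=CC[C@H](O[Si](C)(C)C(C)(C)C)c1ccc2c(OC)ccc(OC)c2c1OC(C)=O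
F2 | step 15 | (1S)-1-[5,8-bis(dichloroboryloxy)-1,4-dioxo-1,4-dihydronaphthalen-2-yl]-4-methylpent-3-enyl 2-methylpropanoate | CC(C)=CC[C@H](OC(=O)C(C)C)C1=CC(=O)c2c(OB(Cl)Cl)ccc(OB(Cl)Cl)c2C1=O
F3 | step 8 | (2Z,4S)-1-(2,5-dimethoxyphenyl)-3-iodo-7-methylocta-2,6-dien-4-ol | CC(C)=CC[C@H](O)/C(I)=C/Cc1cc(OC)ccc1OC
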